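Ring A (C1–C5, C10) is read as a 3,3-dimethylcyclobutanone (C2, C3, C4, C5) that has taken up the C1=C10 olefin. A rhodium-catalysed carboacylation ("cut and sew") inserts the tethered isopropenyl group into the strained C2–C5 bond: C5–C10 closes ring B and creates the quaternary C10, C1–C2 closes ring A, and the C2 ketone that results becomes the equatorial chloride. The precursor is the aldol adduct of the cyclobutanone with a cis-γ-lactone aldehyde carrying C6–C12; the lactone later unfolds into the C8 methylene and the C12 aldehyde, on which an Evans aldol builds the hydroxy succinimide.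

Key step: step 9

Remark: the atom numbers of the target are used for all intermediates (ring A = C1–C5, C10; ring B = C5–C10; C11, C12 side chain; C13–C16 imide; C17 methylene carbon; α = face of H-5, β = face of the C10 methyl). Compounds 1, 4, 9, 22 and 23 are taken as commercial.

Step 1
Reactants: 1 methyl 4-methylpent-3-enoate
Product: 2 methyl (E)-5-hydroxy-4-methylpent-3-enoate
Conditions: SeO2 (0.3 equiv), t-BuOOH, CH2Cl2, rt
Reagents that add atoms: tert-butyl hydroperoxide CC(C)(C)OO
Why: Selenium dioxide allylic oxidation (ene reaction, then [2,3]-sigmatropic shift, SeO2 recycled by the hydroperoxide) attacks the more substituted alkene terminus and, of its two methyl groups, the (E)-methyl, so the (E)-allylic alcohol should form.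

Step 2
Reactants: 2 methyl (E)-5-hydroxy-4-methylpent-3-enoate
Product: 3 methyl (E)-4-methyl-5-(4,4,5,5-tetramethyl-1,3,2-dioxaborolan-2-yl)pent-3-enoate
Conditions: Pd(MeCN)4(BF4)2 (5 mol %), B2pin2, DMSO–MeOH, rt
Reagents that add atoms: bis(pinacolato)diboron CC1(C)OB(OC1(C)C)B1OC(C)(C)C(C)(C)O1
Why: Palladium-catalysed borylation of an allylic alcohol through an η3-allylpalladium intermediate places boron at the unhindered primary terminus and keeps the (E)-geometry, giving the γ-substituted allylboronate needed for an anti-selective allylation.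

Step 3
Reactants: 3 methyl (E)-4-methyl-5-(pinacolboryl)pent-3-enoate; 4 3-(tert-butyldimethylsilyloxy)propanal
Product: 6 (4R,5S)-5-[2-(tert-butyldimethylsilyloxy)ethyl]-4-(prop-1-en-2-yl)oxolan-2-one, via hydroxy ester 5 (not isolated)
Conditions: (R)-TRIP phosphoric acid (5 mol %), 4 Å MS, toluene, −30 °C; then pyridinium p-toluenesulfonate, toluene, 50 °C
Reagents that add atoms: none
Why: Chiral-phosphoric-acid-catalysed allylboration runs through a closed chair transition state in which the (E)-γ-substituent (C11) ends anti to the new hydroxyl while the (R)-acid steers the boronate to the Re face of the aldehyde, which sets C8 (S) and C9 (R); lactonisation of the anti γ-hydroxy ester then gives the cis-lactone.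

Step 4
Reactants: 6 (4R,5S)-5-[2-(tert-butyldimethylsilyloxy)ethyl]-4-(prop-1-en-2-yl)oxolan-2-one
Product: 7 (4R,5S)-5-(2-hydroxyethyl)-4-(prop-1-en-2-yl)oxolan-2-one
Conditions: HF·pyridine, THF–pyridine, 0 °C → rt
Reagents that add atoms: none
Why: Fluoride cleavage of the primary silyl ether under buffered conditions leaves the lactone and the isopropenyl group untouched.

Step 5
Reactants: 7 (4R,5S)-5-(2-hydroxyethyl)-4-(prop-1-en-2-yl)oxolan-2-one
Product: 8 2-[(2S,3R)-5-oxo-3-(prop-1-en-2-yl)oxolan-2-yl]acetaldehyde
Conditions: Dess–Martin periodinane, NaHCO3, CH2Cl2, 0 °C → rt; used at once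
Reagents that add atoms: none
Why: Dess–Martin oxidation is non-basic, which matters because the β-acyloxy aldehyde would lose the lactone carboxylate by E1cB elimination under amine-based oxidations.

Step 6
Reactants: 9 3,3-dimethylcyclobutan-1-one
Product: 10 [(3,3-dimethylcyclobut-1-en-1-yl)oxy]trimethylsilane
Conditions: LiN(i-Pr)2, Me3SiCl (in situ quench), THF, −78 °C
Reagents that add atoms: chlorotrimethylsilane C[Si](C)(C)Cl
Why: Kinetic deprotonation of the symmetric ketone with in situ silyl trapping gives the only possible enol silane and suppresses self-aldol reaction of the strained ketone.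

Step 7
Reactants: 8 2-[(2S,3R)-5-oxo-3-(prop-1-en-2-yl)oxolan-2-yl]acetaldehyde; 10 [(3,3-dimethylcyclobut-1-en-1-yl)oxy]trimethylsilane
Product: 11 (4R,5S)-5-{(2S)-2-[(1R)-2,2-dimethyl-4-oxocyclobutyl]-2-hydroxyethyl}-4-(prop-1-en-2-yl)oxolan-2-one
Conditions: BF3·OEt2 (1.1 equiv, added last to the premixed partners), CH2Cl2, −78 °C
Reagents that add atoms: none
Why: Mukaiyama aldol addition through an open transition state, in which the β-oxygen substituent at C8 directs attack to the aldehyde face that gives the 1,3-anti relationship (C6 S) and the aldehyde chain turns away from the gem-dimethyl carbon of the enol silane, which should give the C5/C6 syn isomer (C5 R); adding the Lewis acid last keeps the intramolecular carbonyl–ene reaction of the aldehyde with the isopropenyl group from competing.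

Step 8
Reactants: 11 (4R,5S)-5-{(2S)-2-[(1R)-2,2-dimethyl-4-oxocyclobutyl]-2-hydroxyethyl}-4-(prop-1-en-2-yl)oxolan-2-one
Product: 12 (4R,5S)-5-{(2S)-2-(tert-butyldimethylsilyloxy)-2-[(1R)-2,2-dimethyl-4-oxocyclobutyl]ethyl}-4-(prop-1-en-2-yl)oxolan-2-one
Conditions: TBSOTf, 2,6-lutidine, CH2Cl2, −78 °C
Reagents that add atoms: tert-butyldimethylsilyl triflate CC(C)(C)[Si](C)(C)OS(=O)(=O)C(F)(F)F
Why: Silyl triflate with a hindered pyridine base silylates the secondary alcohol at low temperature without enolising the cyclobutanone and blocks retro-aldol cleavage in the next step.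

Step 9
Reactants: 12 (4R,5S)-5-{(2S)-2-(tert-butyldimethylsilyloxy)-2-[(1R)-2,2-dimethyl-4-oxocyclobutyl]ethyl}-4-(prop-1-en-2-yl)oxolan-2-one
Product: 13 tricyclic keto lactone: trans-decalin (5α-H, 10β-CH3) with 4,4-dimethyl, C2 ketone, 6α-OTBS and a cis-fused γ-lactone C8(8β-O)–O–C12(=O)–C11H2–C9 (9α-H)
Conditions: [Rh(cod)2]BF4 (5 mol %), DTBM-SEGPHOS (6 mol %, antipode matched to 12), 1,4-dioxane, 80 °C
Reagents that add atoms: none
Why: Monovalent rhodium adds oxidatively into the strained acyl–C5 bond (C2–C5) to give a five-membered acyl–alkyl rhodacycle of trivalent rhodium, the tethered isopropenyl group inserts into Rh–C5 with C10 bonding to C5 and rhodium moving to C1, and acyl–alkyl reductive elimination then joins C1 to C2. The closest known reaction type is the rhodium-catalysed intramolecular carboacylation of olefins by cyclobutanones ("cut and sew"), established for unsaturated partners tethered to the α-carbon (fused products) and for 1,1-disubstituted olefins (quaternary centres). Ring B closes by a 6-exo migratory insertion and ring A by reductive elimination from the seven-membered rhodacycle, a net two-carbon ring expansion of the cyclobutanone in a (4+2) sense. C5 keeps its configuration (retention in oxidative addition and migration), and the new quaternary C10 is set by a chair-like insertion transition state in which C4, the C6 silyloxy group and the C9 side arm are equatorial on the forming ring B, the cis-lactone locks C8/C9, and the tether points away from the metal so that H-5 and the C10 methyl end up anti (trans-decalin, methyl β). The step needs cleavage of the more substituted C2–C5 bond, not C2–C3, and insertion, not decarbonylation or β-elimination: oxidative addition is reversible and only the C2–C5 rhodacycle holds the olefin within reach, C4 carries no β-hydrogen, and the bulky electron-rich bisphosphine disfavours CO extrusion. The ligand antipode is a tuning handle only; control is expected from the four stereocentres of the substrate.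

Step 10
Reactants: 13 tricyclic keto lactone (C2 ketone, 6α-OTBS)
Product: 14 2β-alcohol (axial OH at C2) of the tricyclic lactone
Conditions: LiBH(s-Bu)3, THF, −78 °C
Reagents that add atoms: none
Why: The bulky borohydride delivers hydride to C2 from the α face, because the β face is screened by the axial C4 and C10 methyl groups, so the axial 2β-alcohol should form; the lactone is inert at −78 °C.

Step 11
Reactants: 14 2β-alcohol of the tricyclic lactone
Product: 15 2α-chloride (equatorial Cl at C2) of the tricyclic lactone
Conditions: PPh3, N-chlorosuccinimide, THF, 0 °C → rt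
Reagents that add atoms: N-chlorosuccinimide O=C1CCC(=O)N1Cl
Why: Appel-type deoxychlorination, in which chloride displaces the axial oxyphosphonium group with inversion (SN2) along the open equatorial trajectory on the α face, gives the equatorial 2α-chloride.

Step 12
Reactants: 15 2α-chloro tricyclic lactone
Product: 16 2-(2α-chloro-8β-hydroxy-6α-silyloxy-4,4,10-trimethyl-trans-decalin-9β-yl)-N-methoxy-N-methylacetamide
Conditions: MeNH(OMe)·HCl, AlMe3, CH2Cl2, 0 °C → rt; used without purification
Reagents that add atoms: N,O-dimethylhydroxylamine hydrochloride CNOC.Cl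
Why: Aluminium-amide aminolysis of the lactone (Weinreb amide formation) frees the C8 hydroxyl and turns C12 into an acyl group that can later be reduced selectively to the aldehyde.

Step 13
Reactants: 16 8β-hydroxy Weinreb amide
Product: 17 8-oxo Weinreb amide (2α-Cl, 6α-OTBS)
Conditions: Dess–Martin periodinane, NaHCO3, CH2Cl2, rt
Reagents that add atoms: none
Why: Dess–Martin oxidation of the axial C8 alcohol removes the C8 stereocentre, prevents relactonisation and leaves the C9 side arm in its equatorial, thermodynamically preferred position.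

Step 14
Reactants: 17 8-oxo Weinreb amide
Product: 18 8(17)-methylene Weinreb amide (2α-Cl, 6α-OTBS)
Conditions: Zn, CH2Br2, TiCl4, THF–CH2Cl2, 0 °C → rt
Reagents that add atoms: dibromomethane BrCBr
Why: Takai–Lombardo methylenation is non-basic and ketone-selective, so the hindered, enolisable β-silyloxy ketone should give the exocyclic methylene without β-elimination, epimerisation at C9 or attack on the Weinreb amide.

Step 15
Reactants: 18 8(17)-methylene Weinreb amide (6α-OTBS)
Product: 19 6α-hydroxy 8(17)-methylene Weinreb amide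
Conditions: Bu4NF, THF, 40 °C
Reagents that add atoms: none
Why: Fluoride cleaves the secondary silyl ether, and the equatorial chloride has no antiperiplanar ring hydrogen and should resist elimination.

Step 16
Reactants: 19 6α-hydroxy 8(17)-methylene Weinreb amide
Product: 20 6-oxo 8(17)-methylene Weinreb amide
Conditions: Dess–Martin periodinane, NaHCO3, CH2Cl2, 0 °C; used crude
Reagents that add atoms: none
Why: Buffered Dess–Martin oxidation gives the C6 ketone under conditions that should not move the exocyclic double bond into conjugation.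

Step 17
Reactants: 20 6-oxo 8(17)-methylene Weinreb amide
Product: 21 2-(2α-chloro-6β-hydroxy-4,4,10-trimethyl-8-methylene-trans-decalin-9β-yl)acetaldehyde
Conditions: LiAlH4, THF, −78 → −20 °C; aqueous potassium sodium tartrate
Reagents that add atoms: none
Why: Hydride attacks the C6 ketone from the α face (the β face carries the axial C4 and C10 methyl groups), setting the axial 6β-hydroxyl, and in the same operation reduces the Weinreb amide to the aldehyde through its stable chelated tetrahedral intermediate.

Step 18
Reactants: 22 (R)-4-benzyl-1,3-oxazolidin-2-one; 23 3-cyanopropanoic acid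
Product: 25 4-[(4R)-4-benzyl-2-oxo-1,3-oxazolidin-3-yl]-4-oxobutanenitrile, via mixed pivalic anhydride 24 (not isolated)
Conditions: t-BuCOCl, Et3N, THF, −20 °C; then 22, LiCl, rt
Reagents that add atoms: none
Why: N-Acylation of the oxazolidinone by a mixed pivalic anhydride under LiCl/Et3N activation is a standard preparation of Evans imides.

Step 19
Reactants: 21 hydroxy aldehyde; 25 4-[(4R)-4-benzyl-2-oxo-1,3-oxazolidin-3-yl]-4-oxobutanenitrile
Product: 27 Evans syn-aldol adduct (12S,13R; C13 bearing CH2CN and the acyl oxazolidinone), via dibutylboron enolate 26 (not isolated)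
Conditions: Bu2BOTf, i-Pr2NEt, CH2Cl2, −78 → 0 °C; then 21, −78 → 0 °C; MeOH, pH 7 buffer, H2O2
Reagents that add atoms: none
Why: Evans syn-aldol reaction, in which the (Z)-boron enolate reacts through a Zimmerman–Traxler chair with the benzyl group of the (R)-auxiliary shielding one face, sets C12 (S) and C13 (R); the hindered axial 6β-hydroxyl is expected to be a spectator.

Step 20
Reactants: 27 Evans syn-aldol adduct
Product: 29 Haterumaimide F, via primary amide 28 (not isolated)
Conditions: [PtH(PMe2OH)(PMe2O)2H] (5 mol %), EtOH–H2O, 70 °C; then Et3N, rt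
Reagents that add atoms: water O
Why: Platinum-catalysed hydration converts the nitrile into the primary amide under neutral conditions, and the amide nitrogen then attacks the imide carbonyl (5-exo-trig acyl transfer) with loss of the oxazolidinone, closing the succinimide without touching C12 or C13.

Compound list

1 | methyl 4-methylpent-3-enoate | COC(=O)CC=C(C)C | starting material
2 | methyl (E)-5-hydroxy-4-methylpent-3-enoate | COC(=O)C/C=C(C)/CO | intermediate
3 | methyl (E)-4-methyl-5-(4,4,5,5-tetramethyl-1,3,2-dioxaborolan-2-yl)pent-3-enoate | COC(=O)C/C=C(C)/CB1OC(C)(C)C(C)(C)O1 | intermediate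
4 | 3-(tert-butyldimethylsilyloxy)propanal | O=CCCO[Si](C)(C)C(C)(C)C | starting material
5 | methyl (3R,4S)-6-(tert-butyldimethylsilyloxy)-4-hydroxy-3-(prop-1-en-2-yl)hexanoate | COC(=O)C[C@H](C(C)=C)[C@@H](O)CCO[Si](C)(C)C(C)(C)C | intermediate (not isolated)
6 | (4R,5S)-5-[2-(tert-butyldimethylsilyloxy)ethyl]-4-(prop-1-en-2-yl)oxolan-2-one | O=C1C[C@H](C(C)=C)[C@@H](O1)CCO[Si](C)(C)C(C)(C)C | intermediate
7 | (4R,5S)-5-(2-hydroxyethyl)-4-(prop-1-en-2-yl)oxolan-2-one | O=C1C[C@H](C(C)=C)[C@@H](O1)CCO | intermediate
8 | 2-[(2S,3R)-5-oxo-3-(prop-1-en-2-yl)oxolan-2-yl]acetaldehyde | O=C1C[C@H](C(C)=C)[C@@H](O1)CC=O | intermediate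
9 | 3,3-dimethylcyclobutan-1-one | CC1(C)CC(=O)C1 | starting material
10 | [(3,3-dimethylcyclobut-1-en-1-yl)oxy]trimethylsilane | CC1(C)C=C(O[Si](C)(C)C)C1 | intermediate
11 | (4R,5S)-5-{(2S)-2-[(1R)-2,2-dimethyl-4-oxocyclobutyl]-2-hydroxyethyl}-4-(prop-1-en-2-yl)oxolan-2-one | O=C1C[C@H](C(C)=C)[C@@H](O1)C[C@H](O)[C@@H]2C(=O)CC2(C)C | intermediate
12 | (4R,5S)-5-{(2S)-2-(tert-butyldimethylsilyloxy)-2-[(1R)-2,2-dimethyl-4-oxocyclobutyl]ethyl}-4-(prop-1-en-2-yl)oxolan-2-one | O=C1C[C@H](C(C)=C)[C@@H](O1)C[C@H](O[Si](C)(C)C(C)(C)C)[C@@H]2C(=O)CC2(C)C | intermediate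
13 | tricyclic keto lactone: trans-decalin (5α-H, 10β-CH3), 4,4-dimethyl, 2-oxo, 6α-OTBS, cis-fused γ-lactone C8(β-O)–O–C12(=O)–C11–C9 | O=C1O[C@H]2C[C@H](O[Si](C)(C)C(C)(C)C)[C@H]3C(C)(C)CC(=O)C[C@]3(C)[C@H]2C1 | intermediate
14 | 2β-hydroxy analogue of 13 | O=C1O[C@H]2C[C@H](O[Si](C)(C)C(C)(C)C)[C@H]3C(C)(C)C[C@@H](O)C[C@]3(C)[C@H]2C1 | intermediate
15 | 2α-chloro tricyclic lactone | O=C1O[C@H]2C[C@H](O[Si](C)(C)C(C)(C)C)[C@H]3C(C)(C)C[C@H](Cl)C[C@]3(C)[C@H]2C1 | intermediate
16 | 2-(2α-chloro-8β-hydroxy-6α-(tert-butyldimethylsilyloxy)-4,4,10-trimethyl-trans-decalin-9β-yl)-N-methoxy-N-methylacetamide | O[C@H]1C[C@H](O[Si](C)(C)C(C)(C)C)[C@H]2C(C)(C)C[C@H](Cl)C[C@]2(C)[C@H]1CC(=O)N(C)OC | intermediate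
17 | 8-oxo analogue of 16 | O=C1C[C@H](O[Si](C)(C)C(C)(C)C)[C@H]2C(C)(C)C[C@H](Cl)C[C@]2(C)[C@H]1CC(=O)N(C)OC | intermediate
18 | 8(17)-methylene Weinreb amide (2α-Cl, 6α-OTBS) | C=C1C[C@H](O[Si](C)(C)C(C)(C)C)[C@H]2C(C)(C)C[C@H](Cl)C[C@]2(C)[C@H]1CC(=O)N(C)OC | intermediate
19 | 6α-hydroxy 8(17)-methylene Weinreb amide | C=C1C[C@H](O)[C@H]2C(C)(C)C[C@H](Cl)C[C@]2(C)[C@H]1CC(=O)N(C)OC | intermediate
20 | 6-oxo 8(17)-methylene Weinreb amide | C=C1CC(=O)[C@H]2C(C)(C)C[C@H](Cl)C[C@]2(C)[C@H]1CC(=O)N(C)OC | intermediate
21 | 2-(2α-chloro-6β-hydroxy-4,4,10-trimethyl-8-methylene-trans-decalin-9β-yl)acetaldehyde | C=C1C[C@@H](O)[C@H]2C(C)(C)C[C@H](Cl)C[C@]2(C)[C@H]1CC=O | intermediate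
22 | (R)-4-benzyl-1,3-oxazolidin-2-one | O=C1N[C@H](Cc2ccccc2)CO1 | starting material
23 | 3-cyanopropanoic acid | N#CCCC(=O)O | starting material
24 | 3-cyanopropanoic pivalic anhydride | N#CCCC(=O)OC(=O)C(C)(C)C | intermediate (not isolated)
25 | 4-[(4R)-4-benzyl-2-oxo-1,3-oxazolidin-3-yl]-4-oxobutanenitrile | N#CCCC(=O)N1[C@H](Cc2ccccc2)COC1=O | intermediate
26 | dibutylboron (Z)-enolate of 25 | CCCCB(CCCC)O/C(=C\CC#N)N1[C@H](Cc2ccccc2)COC1=O | intermediate (not isolated)
27 | Evans syn-aldol adduct (12S,13R) of 21 and 25 | C=C1C[C@@H](O)[C@H]2C(C)(C)C[C@H](Cl)C[C@]2(C)[C@H]1C[C@H](O)[C@@H](CC#N)C(=O)N1[C@H](Cc2ccccc2)COC1=O | intermediate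
28 | primary amide from hydration of 27 | C=C1C[C@@H](O)[C@H]2C(C)(C)C[C@H](Cl)C[C@]2(C)[C@H]1C[C@H](O)[C@@H](CC(N)=O)C(=O)N1[C@H](Cc2ccccc2)COC1=O | intermediate (not isolated)
29 | Haterumaimide F (2S,5S,6R,9S,10R,12S,13R) | C=C1C[C@@H](O)[C@H]2C(C)(C)C[C@H](Cl)C[C@]2(C)[C@H]1C[C@H](O)[C@H]1CC(=O)NC1=O | target

Total step count: 20. Longest linear sequence: 18 steps (1 → 29 through steps 1–5, 7–17, 19 and 20).

Steps most likely to fail

1. Step 9 (key step). Oxidative addition at the hindered C2–C5 bond may be outrun by insertion into C2–C3 followed by decarbonylation, the rhodacycle may collapse by β-silyloxy or β-hydride elimination before the 1,1-disubstituted olefin inserts, or the facial preference at C10 may be weak. The fallback sets out from aldehyde 8 and comes back at 13; it forms the same two bonds in one thermal operation by a type 1 intramolecular Diels–Alder reaction and adds the second C4 methyl afterwards. Aldehyde 8 would be extended by a vinylogous Mukaiyama aldol reaction with (E)-tert-butyl[(3-methylbuta-1,3-dien-1-yl)oxy]dimethylsilane (BF3·OEt2, CH2Cl2, −78 °C; same 1,3-anti sense as in step 7) to the δ-hydroxy enal F1, which is silylated (TBSOTf, 2,6-lutidine) to the enal F2 and converted with Et3SiOTf/Et3N under equilibrating conditions into the (1E,3E)-silyloxydiene F3. Heating (toluene, 190 °C, sealed tube) should close rings A and B together, forming C1–C2 and C5–C10, to the octalin F4; the chair-like tether with the lactone and the silyl ether in equatorial-type positions should favour the trans fusion. Selective cleavage of the triethylsilyl ether (pyridinium p-toluenesulfonate, MeOH) gives the allylic alcohol F5, Dess–Martin oxidation gives the enone F6, and conjugate addition of Me2CuLi (Me3SiCl, Et2O, −78 °C) completes the gem-dimethyl group and returns to 13.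

2. Step 7. Discrimination between the syn and anti modes in the open transition state may be poor, and the Lewis-acid-activated aldehyde may close onto its own isopropenyl group by a carbonyl–ene reaction. The fallback sets out from ketone 9 and aldehyde 8 and comes back at 11; it makes no new compound (F0). The ketone would be converted into its chlorozirconocene enolate (LiN(i-Pr)2, THF, −78 °C; then Cp2ZrCl2) and added to 8. Such enolates react through a closed, metal-centred transition state that is syn-selective whatever the enolate geometry, and no free Lewis acid is present to trigger the ene reaction. The facial bias from C8 is expected to be weaker, so the diastereomers may need separation.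

3. Step 11. The oxyphosphonium group may form slowly at the axial hydroxyl flanked by two syn-axial methyl groups, and the axial leaving group may undergo E2 elimination towards the C1 or C3 olefin in place of substitution. The fallback sets out from alcohol 14 and comes back at 15; it replaces the ionic displacement by a radical deoxychlorination. Acylation with methyl chlorooxoacetate (pyridine, CH2Cl2) gives the methyl oxalate F7, and CsOH (THF–H2O, 0 °C) gives the caesium oxalate F8. Irradiation with blue light in the presence of [Ir(dF(CF3)ppy)2(dtbbpy)]PF6 and ethyl trichloroacetate should expel two molecules of CO2, and the secondary C2 radical should take chlorine from the open α face (the β face is shielded by the axial methyl groups), giving the equatorial chloride 15 whatever the alcohol configuration.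

Further compounds

F1 | step 9 | (4R,5S)-5-[(2R,4E)-2-hydroxy-4-methyl-6-oxohex-4-en-1-yl]-4-(prop-1-en-2-yl)oxolan-2-one | O=C1C[C@H](C(C)=C)[C@@H](O1)C[C@H](O)C/C(C)=C/C=O
F2 | step 9 | O-tert-butyldimethylsilyl ether of F1 | O=C1C[C@H](C(C)=C)[C@@H](O1)C[C@H](O[Si](C)(C)C(C)(C)C)C/C(C)=C/C=O
F3 | step 9 | (4R,5S)-5-[(2S,3E,5E)-2-(tert-butyldimethylsilyloxy)-4-methyl-6-(triethylsilyloxy)hexa-3,5-dien-1-yl]-4-(prop-1-en-2-yl)oxolan-2-one | O=C1C[C@H](C(C)=C)[C@@H](O1)C[C@H](O[Si](C)(C)C(C)(C)C)/C=C(C)/C=C/O[Si](CC)(CC)CC
F4 | step 9 | Diels–Alder adduct: trans-fused 3-ene (C3=C4, 4-methyl) with 2β-triethylsilyloxy, 6α-OTBS, 10β-methyl and the cis-fused γ-lactone | O=C1O[C@H]2C[C@H](O[Si](C)(C)C(C)(C)C)[C@H]3C(C)=C[C@@H](O[Si](CC)(CC)CC)C[C@]3(C)[C@H]2C1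
F5 | step 9 | 2β-allylic alcohol from F4 | O=C1O[C@H]2C[C@H](O[Si](C)(C)C(C)(C)C)[C@H]3C(C)=C[C@@H](O)C[C@]3(C)[C@H]2C1
F6 | step 9 | 4-methyl-3-en-2-one (enone) from F5 | O=C1O[C@H]2C[C@H](O[Si](C)(C)C(C)(C)C)[C@H]3C(C)=CC(=O)C[C@]3(C)[C@H]2C1
F0 | step 7 | none | none
F7 | step 11 | methyl oxalate of the 2β-alcohol 14 | O=C1O[C@H]2C[C@H](O[Si](C)(C)C(C)(C)C)[C@H]3C(C)(C)C[C@@H](OC(=O)C(=O)OC)C[C@]3(C)[C@H]2C1
F8 | step 11 | caesium oxalate of the 2β-alcohol 14 | O=C1O[C@H]2C[C@H](O[Si](C)(C)C(C)(C)C)[C@H]3C(C)(C)C[C@@H](OC(=O)C(=O)[O-])C[C@]3(C)[C@H]2C1.[Cs+]
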